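## Analysis of the target

The target is a diaryl ether built from two benzene rings and no other ring: ring A is a methyl benzoate (CO2Me on C1) with a prenyloxy group on C2 and the bridging oxygen on C6, and ring B carries that oxygen on C1', a prenyloxy group on C2', hydrogen on C3', methoxy on C4', a carbon-bound prenyl group on C5' and a hydroxymethyl group on C6'. There is no stereocentre, and none of the three C=C bonds can show E/Z isomerism because each ends in an isopropylidene group, so the problem is one of regiochemistry and chemoselectivity only. The fragile parts are the three trisubstituted alkenes (attacked by acid, peracid and hypochlorous acid), the two aryl prenyl ethers (ionised by acid, rearranged by heat) and the electron-rich benzylic alcohol on C6', which under acid can ionise and cyclise onto the neighbouring C5' prenyl group. The ester carbonyl is shielded by two ortho oxygens, which blocks acyl substitution but not O-alkylation of the carboxylate. Two things make the synthesis hard: ring B has a 1,2,4-trioxygenation pattern in which every oxygen carries a different group (aryl, prenyl, methyl) next to two adjacent carbon substituents, and the central ether is flanked by three ortho substituents on rings that offer little activation for C–O bond formation. The strategy rests on the fact that the groups on O2 of ring A and on O2' and C5' of ring B are the same five-carbon unit and differ from an allyl group only by the terminal isopropylidene. All three can therefore travel through the synthesis as allyl groups and be converted together at the end.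

## Retrosynthetic reasoning

Target 20 to triallyl ester 19 and 2-methyl-2-butene 18. The three C=C bonds of the prenyl groups are cut in one retrosynthetic operation, so one molecule of 19 needs three molecules of 18. These alkenes are the only acid- and oxidant-sensitive sites of 20, and cutting them last means that every earlier step meets only monosubstituted allyl groups. The forward reaction must exchange the terminal CH2 for C(CH3)2 at two allyl ethers and one allylarene without touching the free benzylic alcohol or the ester, so no protecting group is needed on 19.

Ester 19 to acid 17 to aldehyde 16. The O–CH3 bond of the ester and the oxidation level of the ring A carbonyl are adjusted. Ring A is carried as an aldehyde up to 16 because a formyl group is a far better activator for the ether-forming step than an ester that is twisted out of conjugation between two ortho substituents. With an ester in that place the substitution would need temperatures at which aryl allyl ethers begin to undergo Claisen rearrangement. The forward steps are an aldehyde-selective oxidation and a carboxylate O-methylation, both of which leave the benzylic alcohol and the allyl groups alone.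

Aldehyde 16 to phenol 13 and fluoroaldehyde 15. The diaryl ether is cut at the C6–O bond of ring A, not at C1'–O, because ring A can carry an ortho acceptor whereas a leaving group on C1' of ring B would sit para to the C4' methoxy group and ortho to an alkoxy group. Ring B enters as the benzylic alcohol 13 and not as the salicylaldehyde 12 for two reasons: the phenoxide of 13 is electron-rich and a good nucleophile, and the product then has only one formyl group, so the two carbonyl carbons never need to be told apart. Fluoroaldehyde 15 comes from phenol 14 and allyl bromide 2.

Phenol 13 to salicylaldehyde 12 to catechol aldehyde 11 and 2. The hydroxymethyl group is traced to a formyl group, which has a second job: it differentiates O1' from O2'. In the dianion of 11 the oxygen ortho to the formyl group is delocalised and the other is not, so the O2'–allyl bond can be made selectively.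

Catechol aldehyde 11 to methyl ether 10. O2' is carried as a methyl ether up to this point. An allyl ether on O2' could not be present during the Claisen step because it would itself rearrange into C3'. The methyl group comes with the starting material 1 and is removed by chelation between the neighbouring phenol and the methoxy oxygen, which leaves the C4' methoxy group untouched.

Methyl ether 10 to hydroquinone aldehyde 9 to allyl ether 7. The O4'–CH3 bond is cut, and then the C5'–allyl bond is traced to an O4'–allyl ether by an aromatic Claisen rearrangement. The oxygen that delivers the allyl group is the one that ends as methoxy, so nothing is wasted. The formyl group is already in place at this stage because it steers the migration to C5' (between C4' and C6') and afterwards distinguishes the free C4' phenol from the hydrogen-bonded C1' phenol in the methylation.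

Allyl ether 7 to phenol 5 to aldehyde 3 to 1 and 2. The C6'–CHO bond is cut by a phenol-directed ortho-formylation, which can only go to C6' because the other ortho position carries the methoxy group. The C1'–O bond is traced to the formyl carbon of 3 by a Dakin-type oxidation. Starting from 1, which has a single phenol, fixes the position of the O4' allyl group without any selective alkylation of two phenols.

## Alternatives that were turned down

Alternative 1: Ring B would be built on the ether oxygen by a photochemical benzannulation through a ketene. The disconnection cuts C1'–C2', C2'–C3', C4'–C5' and C5'–C6'. Irradiation of diazo enone A2, which already holds ring A as an enol ether, in the presence of methoxyacetylene A3 triggers Wolff rearrangement, ketene–alkyne [2+2] addition, four-electron ring opening and six-electron ring closure to phenol A1. O-Prenylation on C2' and desilylation would follow. In its favour, the annulation delivers the hexasubstituted ring with its three oxygens already differentiated, needs no Claisen regiochemistry and no selective alkylation, and makes the hindered ether bond as a simple enol ether before ring B exists. On these points it is stronger than the chosen route. Against it: A2 carries a CH2 group on the diazo carbon, so 1,2-hydrogen shift competes with the Wolff step; the aryl prenyl ether and the enol ether absorb the same light and can cleave or isomerise; A3 is volatile and polymerises; and A2 is a long linear target in itself. The chosen route instead uses two bought aromatic rings, ground-state chemistry only, and keeps all three side chains as allyl groups in 19 until step 13.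

Alternative 2: The C6–O ether bond and the C1–carboxyl bond of ring A would be made together. Fluoride-induced elimination from silyl triflate A5 releases aryne A6; the phenoxide of A7 adds at the aryne carbon remote from the alkoxy group, and the aryl anion, now flanked by two oxygens, is carboxylated by carbon dioxide A8 to give acid A4. O-Methylation and desilylation would follow. In its favour, one step at room temperature forms the tri-ortho-substituted ether without any activating group and sets the ester carbon as well, with regiochemistry secured by the inductive effect of the alkoxy group. This is more direct than the formyl-activated substitution, oxidation and esterification of steps 10 to 12. Against it: the aryl anion is more easily protonated by the phenol than carboxylated, and the phenoxide itself binds A8 reversibly; the fluoride source threatens the silyl ether; A6 undergoes ene reactions with trisubstituted alkenes bearing allylic hydrogens, and three prenyl groups are present. A7 must also be made with its carbon-bound prenyl group in place, which a Claisen rearrangement cannot deliver directly, so a metathesis would be needed anyway. The chosen route exposes only allyl groups to its coupling step.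

Alternative 3: Ring A would be built by cycloaddition, cutting C1–C2 and C5–C6. 3-Hydroxy-2-pyrone A10 and ynoate A11 undergo Diels–Alder addition, and the bridged adduct loses A8 to give salicylate A9. O-Prenylation and desilylation would follow. In its favour, the ring A phenol emerges free and differentiated, the ester is in place, and the ether oxygen is installed before aromatisation, so no substitution on a hindered arene is needed; the regiochemistry is set by the polarity of both partners. Against it: the aryloxy group donates into the β-carbon of A11 and lowers its dienophilicity; A11 is an ynol ether that is hard to make from a doubly ortho-substituted phenol and is easily hydrolysed; thermal cycloaddition and loss of A8 need temperatures at which aryl prenyl ethers rearrange. Ring A is also the part that can be bought, so building it de novo spends steps where the chosen route spends one (step 9). The chosen route puts its steps into ring B, where the difficulty lies.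

Key step: step 13

## Route

Remark: compounds 1, 2, 14 and 18 are taken as commercial; the target has no stereocentre and no E/Z element, so no SMILES string carries a stereo descriptor, and the transient dienone 8 is racemic.

Step 1
Reactants: 1 4-hydroxy-2-methoxybenzaldehyde; 2 allyl bromide
Product: 3 4-(allyloxy)-2-methoxybenzaldehyde
Conditions: K2CO3, DMF, rt
Reagents that add atoms: none
Why: Williamson ether synthesis on the only phenol of 1; no second hydroxyl competes, so the allyl group is placed on the future O4' without any selectivity problem.

Step 2
Reactants: 3 4-(allyloxy)-2-methoxybenzaldehyde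
Product: 5 4-(allyloxy)-2-methoxyphenol, via aryl formate 4 (not isolated)
Conditions: 30% H2O2, cat. H2SO4, MeOH, rt
Reagents that add atoms: hydrogen peroxide, OO
Why: Acid-catalysed Dakin (Baeyer–Villiger-type) oxidation: the peroxide adds to the protonated aldehyde, the aryl group, made electron-rich by its ortho and para alkoxy groups, migrates to oxygen to give formate 4, and methanol cleaves the formate in the same pot. No peracid is present, so the allyl C=C is not epoxidised.

Step 3
Reactants: 5 4-(allyloxy)-2-methoxyphenol
Product: 7 5-(allyloxy)-2-hydroxy-3-methoxybenzaldehyde, via ortho-hydroxymethyl phenol 6 (not isolated)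
Conditions: MgCl2, Et3N, (CH2O)n, MeCN, reflux; then 1 M HCl
Reagents that add atoms: paraformaldehyde (source of formaldehyde), C=O
Why: Magnesium-mediated ortho-formylation of a phenol (Casnati–Skattebøl): the phenoxide held on MgCl2 as ArOMgCl delivers formaldehyde to the only free ortho carbon (the other carries the methoxy group, the para carbon the allyloxy group), and the ArCH2OMgCl alkoxide of 6 passes hydride to a second formaldehyde to give the salicylaldehyde.

Step 4
Reactants: 7 5-(allyloxy)-2-hydroxy-3-methoxybenzaldehyde
Product: 9 6-allyl-2,5-dihydroxy-3-methoxybenzaldehyde, via ortho-dienone 8 (not isolated)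
Conditions: PhNEt2, 190 °C, argon
Reagents that add atoms: none
Why: Aromatic Claisen rearrangement ([3,3] shift, then enolisation of dienone 8). The allyl group should go to C6 and not to C4 because the hydrogen-bonded salicylaldehyde unit fixes the C5–C6 bond as the more double one, a meta acceptor directs toward its own ortho position, and the meta methoxy group directs to the position para to itself, which is also C6.

Step 5
Reactants: 9 6-allyl-2,5-dihydroxy-3-methoxybenzaldehyde
Product: 10 6-allyl-2-hydroxy-3,5-dimethoxybenzaldehyde
Conditions: MeI (1.1 equiv), K2CO3 (1.1 equiv), acetone, rt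
Reagents that add atoms: iodomethane, CI
Why: Williamson methylation that tells the two phenols apart: the C2 hydroxyl is hydrogen-bonded to the formyl group and its anion is a weakly nucleophilic vinylogous carboxylate, so the C5 phenoxide should react first, as in the 5-O-alkylation of 2,5-dihydroxybenzaldehyde. Any doubly methylated material should lose its C2 methyl group again under the chelating Lewis acid of step 6.

Step 6
Reactants: 10 6-allyl-2-hydroxy-3,5-dimethoxybenzaldehyde
Product: 11 6-allyl-2,3-dihydroxy-5-methoxybenzaldehyde
Conditions: AlCl3, pyridine, CH2Cl2, reflux; then dilute HCl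
Reagents that add atoms: none
Why: Chelation-directed aryl methyl ether cleavage: aluminium bridges the C2 phenoxide and the adjacent C3 methoxy oxygen and activates only that methyl group toward chloride, while the C5 methoxy group has no neighbouring donor. This is the standard conversion of 2-methoxyphenols such as o-vanillin into catechols, and the pyridine takes up HCl so that the allyl C=C should not be hydrochlorinated.

Step 7
Reactants: 11 6-allyl-2,3-dihydroxy-5-methoxybenzaldehyde; 2 allyl bromide
Product: 12 6-allyl-3-(allyloxy)-2-hydroxy-5-methoxybenzaldehyde
Conditions: NaH (2.05 equiv), DMF, 0 °C; then 2 (1.0 equiv), 0 °C to rt; aqueous HCl quench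
Reagents that add atoms: none
Why: Regioselective Williamson alkylation of a catechol dianion: the C2 oxygen is delocalised into the formyl group and the C3 oxygen is not, so one equivalent of 2 should go to O3, as known for 2,3-dihydroxybenzaldehyde. No excess of strong base is used, so the carbon-bound allyl group is not isomerised to a propenyl group.

Step 8
Reactants: 12 6-allyl-3-(allyloxy)-2-hydroxy-5-methoxybenzaldehyde
Product: 13 3-allyl-6-(allyloxy)-2-(hydroxymethyl)-4-methoxyphenol
Conditions: NaBH4, MeOH/THF, 0 °C; neutral work-up
Reagents that add atoms: none
Why: Hydride reduction of the aldehyde, the only reducible group in 12. The work-up is kept neutral because the electron-rich ortho-hydroxybenzyl alcohol ionises under acid.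

Step 9
Reactants: 14 2-fluoro-6-hydroxybenzaldehyde; 2 allyl bromide
Product: 15 2-(allyloxy)-6-fluorobenzaldehyde
Conditions: K2CO3, DMF, 50 °C
Reagents that add atoms: none
Why: Williamson ether synthesis; alkylation by 2 is much faster than any substitution of the fluoride by the deactivated phenoxide.

Step 10
Reactants: 13 3-allyl-6-(allyloxy)-2-(hydroxymethyl)-4-methoxyphenol; 15 2-(allyloxy)-6-fluorobenzaldehyde
Product: 16 2-(allyloxy)-6-[3-allyl-6-(allyloxy)-2-(hydroxymethyl)-4-methoxyphenoxy]benzaldehyde
Conditions: K2CO3, DMSO, 85 °C, argon
Reagents that add atoms: none
Why: Nucleophilic aromatic substitution (addition–elimination): the electron-rich phenoxide of 13 attacks the fluorine-bearing carbon of 15, the ortho formyl group stabilises the Meisenheimer intermediate, and fluoride leaves. K2CO3 deprotonates the phenol but not the benzylic alcohol, and 85 °C is far below the onset of Claisen rearrangement of the aryl allyl ethers.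

Step 11
Reactants: 16 2-(allyloxy)-6-[3-allyl-6-(allyloxy)-2-(hydroxymethyl)-4-methoxyphenoxy]benzaldehyde
Product: 17 2-(allyloxy)-6-[3-allyl-6-(allyloxy)-2-(hydroxymethyl)-4-methoxyphenoxy]benzoic acid
Conditions: NaClO2, NaH2PO4, 2-methyl-2-butene 18 (large excess, scavenger), t-BuOH/THF/H2O, 0 °C to rt
Reagents that add atoms: sodium chlorite (NaClO2), [Na+].[O-]Cl=O
Why: Pinnick oxidation: chlorous acid adds to the aldehyde and fragments to the acid and hypochlorous acid, which the trisubstituted alkene 18 captures much faster than the monosubstituted allyl groups or ring B can. The primary benzylic alcohol is not oxidised by chlorite.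

Step 12
Reactants: 17 2-(allyloxy)-6-[3-allyl-6-(allyloxy)-2-(hydroxymethyl)-4-methoxyphenoxy]benzoic acid
Product: 19 methyl 2-(allyloxy)-6-[3-allyl-6-(allyloxy)-2-(hydroxymethyl)-4-methoxyphenoxy]benzoate
Conditions: MeI, KHCO3, DMF, rt
Reagents that add atoms: iodomethane, CI
Why: O-Alkylation of the carboxylate (SN2 at the methyl group), which avoids attack at the hindered 2,6-disubstituted carbonyl carbon. KHCO3 deprotonates only the acid, so the benzylic alcohol is not methylated.

Step 13
Reactants: 19 methyl 2-(allyloxy)-6-[3-allyl-6-(allyloxy)-2-(hydroxymethyl)-4-methoxyphenoxy]benzoate; 18 2-methyl-2-butene (three equivalents are consumed, taken from a large excess)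
Product: 20 methyl 2-[2-(hydroxymethyl)-4-methoxy-3-(3-methylbut-2-enyl)-6-(3-methylbut-2-enyloxy)phenoxy]-6-(3-methylbut-2-enyloxy)benzoate
Conditions: (H2IMes)(PCy3)Cl2Ru=CHPh (second-generation Grubbs catalyst, 10 mol% in two portions), 18/CH2Cl2 (18 as co-solvent, large excess), 1,4-benzoquinone (10 mol%), 35 °C, sealed tube
Reagents that add atoms: 2-methyl-2-butene 18, CC=C(C)C (each of the three allyl groups takes its isopropylidene carbon and two methyl groups from its own molecule of 18)
Why: Olefin cross-metathesis by the metal alkylidene/metallacyclobutane (Chauvin) mechanism; the closest known reaction type is the conversion of allylarenes and aryl allyl ethers into prenyl compounds with 18 and catalysts of the type (H2IMes)(PCy3)Cl2Ru=CHPh. After loss of PCy3 the ruthenium alkylidene adds to a terminal C=C of 19 to give a metallacyclobutane that opens to Ru=CH–CH2–X, where X is O2 of ring A, O2' or C5' of ring B. This alkylidene adds to 18 with the C(CH3)2 end next to the alkylidene carbon, and cycloreversion releases X–CH2–CH=C(CH3)2 and Ru=CHCH3, which picks up the next allyl group and sheds propene, so that one molecule of 19 consumes three molecules of 18 and gives off three of propene. No ring closes and no stereocentre or E/Z element is created, because each new alkene ends in two methyl groups. The step needs all three sites to react and each to react only once: the three terminal alkenes are unhindered at the reacting carbon and should exchange at comparable rates, while the trisubstituted products re-enter the cycle only slowly. The large excess of 18 makes capture by 18 much faster than homodimerisation or ring closure between two allyl groups of one molecule (a twelve-membered or larger ring), and crotyl-type by-products from the ethylidene are carried on to the same prenyl end groups. The free benzylic alcohol and the hindered ester are tolerated by this catalyst, and the benzoquinone and the low temperature restrain ruthenium hydride species that would isomerise allyl ethers to propenyl ethers.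

## Compound list

1 | 4-hydroxy-2-methoxybenzaldehyde | COc1cc(O)ccc1C=O | starting material
2 | allyl bromide (3-bromoprop-1-ene) | C=CCBr | starting material
3 | 4-(allyloxy)-2-methoxybenzaldehyde | COc1cc(OCC=C)ccc1C=O | intermediate
4 | 4-(allyloxy)-2-methoxyphenyl formate | COc1cc(OCC=C)ccc1OC=O | intermediate
5 | 4-(allyloxy)-2-methoxyphenol | COc1cc(OCC=C)ccc1O | intermediate
6 | 4-(allyloxy)-2-(hydroxymethyl)-6-methoxyphenol (held on MgCl2 as its ArOMgCl/ArCH2OMgCl salt in the flask) | COc1cc(OCC=C)cc(CO)c1O | intermediate
7 | 5-(allyloxy)-2-hydroxy-3-methoxybenzaldehyde | COc1cc(OCC=C)cc(C=O)c1O | intermediate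
8 | 6-allyl-2-hydroxy-3-methoxy-5-oxocyclohexa-1,3-diene-1-carbaldehyde (racemic) | O=CC1=C(O)C(OC)=CC(=O)C1CC=C | intermediate
9 | 6-allyl-2,5-dihydroxy-3-methoxybenzaldehyde | COc1cc(O)c(CC=C)c(C=O)c1O | intermediate
10 | 6-allyl-2-hydroxy-3,5-dimethoxybenzaldehyde | COc1cc(OC)c(CC=C)c(C=O)c1O | intermediate
11 | 6-allyl-2,3-dihydroxy-5-methoxybenzaldehyde | COc1cc(O)c(O)c(C=O)c1CC=C | intermediate
12 | 6-allyl-3-(allyloxy)-2-hydroxy-5-methoxybenzaldehyde | COc1cc(OCC=C)c(O)c(C=O)c1CC=C | intermediate
13 | 3-allyl-6-(allyloxy)-2-(hydroxymethyl)-4-methoxyphenol | COc1cc(OCC=C)c(O)c(CO)c1CC=C | intermediate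
14 | 2-fluoro-6-hydroxybenzaldehyde | O=Cc1c(O)cccc1F | starting material
15 | 2-(allyloxy)-6-fluorobenzaldehyde | O=Cc1c(OCC=C)cccc1F | intermediate
16 | 2-(allyloxy)-6-[3-allyl-6-(allyloxy)-2-(hydroxymethyl)-4-methoxyphenoxy]benzaldehyde | O=Cc1c(OCC=C)cccc1Oc1c(OCC=C)cc(OC)c(CC=C)c1CO | intermediate
17 | 2-(allyloxy)-6-[3-allyl-6-(allyloxy)-2-(hydroxymethyl)-4-methoxyphenoxy]benzoic acid | OC(=O)c1c(OCC=C)cccc1Oc1c(OCC=C)cc(OC)c(CC=C)c1CO | intermediate
18 | 2-methyl-2-butene | CC=C(C)C | starting material
19 | methyl 2-(allyloxy)-6-[3-allyl-6-(allyloxy)-2-(hydroxymethyl)-4-methoxyphenoxy]benzoate | COC(=O)c1c(OCC=C)cccc1Oc1c(OCC=C)cc(OC)c(CC=C)c1CO | intermediate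
20 | methyl 2-[2-(hydroxymethyl)-4-methoxy-3-(3-methylbut-2-enyl)-6-(3-methylbut-2-enyloxy)phenoxy]-6-(3-methylbut-2-enyloxy)benzoate | COC(=O)c1c(OCC=C(C)C)cccc1Oc1c(OCC=C(C)C)cc(OC)c(CC=C(C)C)c1CO | target

## Step count and least certain steps

Total: 13 steps. Longest linear sequence: 12 steps (steps 1 to 8 and 10 to 13, from 1); step 9 is a one-step branch.

Step 13 (key step). The most likely failure is incomplete exchange at one of the three sites, or migration of the C=C bond of an allyl ether into conjugation with oxygen under ruthenium hydride species formed as the catalyst decays. Either leaves mixtures that differ from 20 by one carbon unit and are hard to separate. The fallback builds the isopropylidene ends by carbonyl olefination instead. It sets out from 19: silylation of the benzylic alcohol (tert-butyldimethylsilyl chloride, imidazole, CH2Cl2) would give methyl 2-(allyloxy)-6-[3-allyl-6-(allyloxy)-2-(tert-butyldimethylsilyloxymethyl)-4-methoxyphenoxy]benzoate F1. Lemieux–Johnson cleavage (cat. OsO4, NaIO4, 2,6-lutidine, dioxane/water) would turn the three vinyl ends into the trialdehyde methyl 2-[2-(tert-butyldimethylsilyloxymethyl)-4-methoxy-6-(2-oxoethoxy)-3-(2-oxoethyl)phenoxy]-6-(2-oxoethoxy)benzoate F2. Threefold Wittig reaction with isopropylidenetriphenylphosphorane (from isopropyltriphenylphosphonium iodide and n-BuLi, THF, −78 °C to 0 °C) would give methyl 2-[2-(tert-butyldimethylsilyloxymethyl)-4-methoxy-3-(3-methylbut-2-enyl)-6-(3-methylbut-2-enyloxy)phenoxy]-6-(3-methylbut-2-enyloxy)benzoate F3, and Bu4NF in THF would return to the route at 20.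

Step 10. The phenoxide of 13 is flanked by two ortho substituents and carries a free benzylic hydroxyl. Besides slow attack, the likely losses are O-arylation through the alcohol or loss of water from the ortho-hydroxybenzyl alcohol to a quinone methide that condenses with phenoxide. The fallback masks the alcohol. It sets out from 13: tert-butyldimethylsilyl chloride and imidazole (any aryl silyl ether being cleaved again with K2CO3 in MeOH) would give 3-allyl-6-(allyloxy)-2-(tert-butyldimethylsilyloxymethyl)-4-methoxyphenol F4. Substitution on 15 under the conditions of step 10 would give 2-(allyloxy)-6-[3-allyl-6-(allyloxy)-2-(tert-butyldimethylsilyloxymethyl)-4-methoxyphenoxy]benzaldehyde F5, and Bu4NF in THF would return to the route at 16.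

Step 4. The allyl group could migrate to C4 instead of C6, and the hydroquinone aldehyde could oxidise or cyclise at 190 °C. The fallback runs the rearrangement before the formyl group is introduced, on a substrate whose regiochemistry follows that of 3,4-dialkoxyphenyl allyl ethers (migration para to the meta alkoxy group). It sets out from 5: pivaloyl chloride and pyridine would give 4-(allyloxy)-2-methoxyphenyl pivalate F6. Heating in PhNEt2 at 190 °C would give 5-allyl-4-hydroxy-2-methoxyphenyl pivalate F7. MeI and K2CO3 in acetone would give 5-allyl-2,4-dimethoxyphenyl pivalate F8, and KOH in aqueous MeOH would give 5-allyl-2,4-dimethoxyphenol F9. Magnesium-mediated ortho-formylation of F9 under the conditions of step 3 would return to the route at 10.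

Step 11. Hypochlorous acid that escapes the scavenger could chlorinate ring B at C3', which lies between two alkoxy groups, or add to the allyl groups. The fallback avoids any oxidation of the coupled molecule by bringing ring A in at the ester level. Methyl 2-fluoro-6-hydroxybenzoate F10 and 2 (K2CO3, DMF) would give methyl 2-(allyloxy)-6-fluorobenzoate F11. Setting out from 13, substitution on F11 (Cs2CO3, DMSO, 105 to 110 °C) would return to the route at 19, replacing steps 10 to 12. It is held in reserve because the ester activates less than the formyl group and the temperature needed comes close to that of allyl ether rearrangement.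

## Further compounds

F1 | step 13 | methyl 2-(allyloxy)-6-[3-allyl-6-(allyloxy)-2-(tert-butyldimethylsilyloxymethyl)-4-methoxyphenoxy]benzoate | COC(=O)c1c(OCC=C)cccc1Oc1c(OCC=C)cc(OC)c(CC=C)c1CO[Si](C)(C)C(C)(C)C
F2 | step 13 | methyl 2-[2-(tert-butyldimethylsilyloxymethyl)-4-methoxy-6-(2-oxoethoxy)-3-(2-oxoethyl)phenoxy]-6-(2-oxoethoxy)benzoate | COC(=O)c1c(OCC=O)cccc1Oc1c(OCC=O)cc(OC)c(CC=O)c1CO[Si](C)(C)C(C)(C)C
F3 | step 13 | methyl 2-[2-(tert-butyldimethylsilyloxymethyl)-4-methoxy-3-(3-methylbut-2-enyl)-6-(3-methylbut-2-enyloxy)phenoxy]-6-(3-methylbut-2-enyloxy)benzoate | COC(=O)c1c(OCC=C(C)C)cccc1Oc1c(OCC=C(C)C)cc(OC)c(CC=C(C)C)c1CO[Si](C)(C)C(C)(C)C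
F4 | step 10 | 3-allyl-6-(allyloxy)-2-(tert-butyldimethylsilyloxymethyl)-4-methoxyphenol | COc1cc(OCC=C)c(O)c(CO[Si](C)(C)C(C)(C)C)c1CC=C
F5 | step 10 | 2-(allyloxy)-6-[3-allyl-6-(allyloxy)-2-(tert-butyldimethylsilyloxymethyl)-4-methoxyphenoxy]benzaldehyde | O=Cc1c(OCC=C)cccc1Oc1c(OCC=C)cc(OC)c(CC=C)c1CO[Si](C)(C)C(C)(C)C
F6 | step 4 | 4-(allyloxy)-2-methoxyphenyl pivalate | COc1cc(OCC=C)ccc1OC(=O)C(C)(C)C
F7 | step 4 | 5-allyl-4-hydroxy-2-methoxyphenyl pivalate | COc1cc(O)c(CC=C)cc1OC(=O)C(C)(C)C
F8 | step 4 | 5-allyl-2,4-dimethoxyphenyl pivalate | COc1cc(OC)c(CC=C)cc1OC(=O)C(C)(C)C
F9 | step 4 | 5-allyl-2,4-dimethoxyphenol | COc1cc(OC)c(CC=C)cc1O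
F10 | step 11 | methyl 2-fluoro-6-hydroxybenzoate | COC(=O)c1c(O)cccc1F
F11 | step 11 | methyl 2-(allyloxy)-6-fluorobenzoate | COC(=O)c1c(OCC=C)cccc1F
A1 | alternative 1 | methyl 2-[2-(tert-butyldimethylsilyloxymethyl)-6-hydroxy-4-methoxy-3-(3-methylbut-2-enyl)phenoxy]-6-(3-methylbut-2-enyloxy)benzoate | COC(=O)c1c(OCC=C(C)C)cccc1Oc1c(O)cc(OC)c(CC=C(C)C)c1CO[Si](C)(C)C(C)(C)C
A2 | alternative 1 | methyl 2-{[2-(tert-butyldimethylsilyloxymethyl)-4-diazo-7-methyl-3-oxoocta-1,6-dienyl]oxy}-6-(3-methylbut-2-enyloxy)benzoate (enone geometry not specified) | COC(=O)c1c(OCC=C(C)C)cccc1OC=C(CO[Si](C)(C)C(C)(C)C)C(=O)C(=[N+]=[N-])CC=C(C)C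
A3 | alternative 1 | methoxyacetylene | COC#C
A4 | alternative 2 | 2-[2-(tert-butyldimethylsilyloxymethyl)-4-methoxy-3-(3-methylbut-2-enyl)-6-(3-methylbut-2-enyloxy)phenoxy]-6-(3-methylbut-2-enyloxy)benzoic acid | OC(=O)c1c(OCC=C(C)C)cccc1Oc1c(OCC=C(C)C)cc(OC)c(CC=C(C)C)c1CO[Si](C)(C)C(C)(C)C
A5 | alternative 2 | 3-(3-methylbut-2-enyloxy)-2-(trimethylsilyl)phenyl trifluoromethanesulfonate | CC(C)=CCOc1cccc(OS(=O)(=O)C(F)(F)F)c1[Si](C)(C)C
A6 | alternative 2 | 3-(3-methylbut-2-enyloxy)benzyne (1-(3-methylbut-2-enyloxy)cyclohexa-1,3-dien-5-yne) | CC(C)=CCOC1=CC=CC#C1
A7 | alternative 2 | 2-(tert-butyldimethylsilyloxymethyl)-4-methoxy-3-(3-methylbut-2-enyl)-6-(3-methylbut-2-enyloxy)phenol | COc1cc(OCC=C(C)C)c(O)c(CO[Si](C)(C)C(C)(C)C)c1CC=C(C)C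
A8 | alternative 2 | carbon dioxide | O=C=O
A9 | alternative 3 | methyl 2-hydroxy-6-[2-(tert-butyldimethylsilyloxymethyl)-4-methoxy-3-(3-methylbut-2-enyl)-6-(3-methylbut-2-enyloxy)phenoxy]benzoate | COC(=O)c1c(O)cccc1Oc1c(OCC=C(C)C)cc(OC)c(CC=C(C)C)c1CO[Si](C)(C)C(C)(C)C
A10 | alternative 3 | 3-hydroxy-2H-pyran-2-one | O=c1occcc1O
A11 | alternative 3 | methyl 3-[2-(tert-butyldimethylsilyloxymethyl)-4-methoxy-3-(3-methylbut-2-enyl)-6-(3-methylbut-2-enyloxy)phenoxy]prop-2-ynoate | COC(=O)C#COc1c(OCC=C(C)C)cc(OC)c(CC=C(C)C)c1CO[Si](C)(C)C(C)(C)C
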